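Solid substrate plus target stayed close to the charge in the earlier runs: 96.9 % at 1.00 min in the south run and 97.0 % at 1.33 min in the south-west run, and target later reached the charge in both. With that ledger, I wanted to know how long a flask with 11 mM of catalyst needed to empty its solid.

| setting | south | south-west | flask |
|---|---|---|---|
| solid substrate | 0.67 M | 0.67 M | 0.67 M |
| catalyst | 5.5 mM (in portions, 3) | 8.2 mM (in portions, 3) | 11 mM (in portions, 3) |
| remark | run made earlier; portions every 3.0 s | run made earlier; portions every 3.0 s | the portions of catalyst follow each other after 3.0 s, the first at the start |
| time |  |  | 8.0 min |

- south (time / min: solid substrate / %, target / %): 1.00: 40.1, 56.8; 2.00: 0.4, 99.8; 3.00: 0, 99.6; 4.00: 0, 100.2; 5.00: 0, 100.3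
- south-west (time / min: solid substrate / %, target / %): 0.417: 75.0, 25.0; 1.33: 15.7, 81.3; 2.00: 0, 99.6; 3.00: 0, 100.6; 5.00: 0, 100.2

(readings scatter by 0.5 percentage points)

- solid substrate is a solid; its amount is given per volume of the solution
- at the start none of the solid substrate is in solution
- what has only dissolved of solid substrate counts as not reacted
- the reaction counts as stopped when no species that holds the solid substrate changes by six tenths of a point or more over the second half of the time

1. why nothing more happens at 8.0 min, or that something still does (for what has run out or reacted, a solid counts together with what of it has only dissolved) (forward and back rates have come level / it is still moving / all of the solid substrate has reacted / no working catalyst is left)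
2. part of the solid substrate that has turned into other species by 8.0 min (what has only dissolved does not count)
3. target at 8.0 min, in percent of the solid substrate charged

I built the flask up one process at a time. With catalytic turnover as the main step, the pace should have followed the catalyst, and the south-west run held 1.49 times the charge of the south run. So I took the first reading of the south run and got 1.67 min as its clearing time: the time of a reading divided by the share of solid lost by then. The south-west run gave 1.67 min, about the same, so I added dissolution as the rate-limiting step and expected the same clearing time from the new flask. The 3.10 % missing from the south run at 1.00 min I took as dissolved and unreacted. Then came the rest. The portions ended after 6.00 s, far shorter than the clearing time, and target still stood at 100.3 % at 5.00 min in the south run, so I counted on no loss. The asked 8.0 min was 4.79 clearing times, and I expected the solid substrate to have reacted and target to stand at the charge.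

The forecast gave all of the solid substrate has reacted, conversion 100 % and target 100 %, and its reading of the loss of solid was that it “suggests dissolution of the solid limits the rate, not catalysis”.

The flask gave all of the solid substrate has reacted, with conversion 100 % and target 100 %.

    solid substrate ⇌ starting material, rate k1*(cs1 - [starting material]) while solid is left; crystals form when [starting material] > cs1 (solubility = 0.150 M, k = 0.0525 s⁻¹)
    starting material + catalyst → catalyst + target (k = 56.6 M⁻¹ s⁻¹)

The flask held 74.1 % of its solid at 0.400 min, which gives a clearing time of 1.54 min, a little shorter than the south run's. I then took a neighbour charged with 1.1 M of solid substrate. Holding the south run's pace of 0.401 M min⁻¹, its clearing time came to 2.74 min, shorter than the asked time. That neighbour gave target 100 %, with 0 % of its charge left. With the catalyst and the time held as in the flask, target at the asked time had moved by 5 points at 3.66 M of solid substrate.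

The data are simulated on assumed constants; the scatter is artificial.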